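**Numbering used throughout:** 1–5 pyrone branch, 6–9 ketene acetal branch, 10–13 ring B arene, 14–19 ring A branch, 20–22 depside and target.

## Analysis of the target

Stenosporic acid 22 is a depside, two benzene rings joined only by an aryl ester. Ring A is a 2-hydroxy-4-methoxy-6-propylbenzoyl unit. Ring B is a 2-hydroxy-6-pentylbenzoic acid whose C4 oxygen carries the ring A acyl group. There are no stereocentres, so the problem is regiochemistry and telling oxygen functions apart: the C2 hydroxyl and C4 methyl ether on ring A, and the C2 hydroxyl, C4 ester oxygen and carboxylic acid on ring B. The depside ester is an activated aryl ester with two ortho substituents on its acyl side, so it is hard to form and easily cleaved by bases and nucleophiles. The ring B salicylic acid decarboxylates on heating or in acid, so the last steps must be neutral and mild. The strategy rests on one mapping: C1 (carboxyl), C2 (oxygen), C3 and C6 (pentyl) of ring B are C5, C4, C3 and C6 of a 4-oxy-6-pentyl-2-pyrone-5-carboxylate. Only C4 with its oxygen and C5 then have to be added, as the two carbons of a ketene acetal, and the C4 oxygen arrives with a protecting group different from the one on C2.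

## Retrosynthetic reasoning

**22 to 21.** The three oxygen–benzyl bonds (ring A C2 ether, ring B C2 ether, ring B ester) are cut last. All three fall in one neutral hydrogenolysis, which the depside ester and the decarboxylation-prone acid should tolerate.

**21 to 13 and 19.** The depside acyl–oxygen bond is the only link between the rings, so cutting it gives the most convergent plan. Phenol 13 has a single free hydroxyl, so the site of acylation is not in question. The forward reaction must push the 2,6-disubstituted acid 19 onto a moderately nucleophilic phenol, which is why an acylium-like donor, the mixed anhydride 20, is planned.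

**13 to 12.** The C4 oxygen of ring B is carried as a silyl ether, orthogonal to the benzyl groups, so a fluoride source frees it alone.

**12 to 5 and 9 (key disconnection).** Ring B is cut at C5–C6 and C3–C4. This leaves C6–C1–C2–C3 with the pentyl, carboxyl and C2 oxygen already in place, which is the diene of pyrone 5, and a two-carbon piece whose oxygenated carbon becomes C4, which is ketene acetal 9. The gain is an aromatic ring at the right oxidation level, with regiochemistry set by polarity and with O2 and O4 differently protected from the start. The forward reaction has to achieve a head-to-tail cycloaddition to lactone 10, decarboxylative cycloreversion to diene 11, and elimination to 12. A bis-silyl acetal is used in place of a mixed alkyl silyl acetal because the elimination from the ketal carbon cannot be steered with confidence. Loss of the silyloxy group from a mixed ketal would leave an unusable aryl alkyl ether, whereas with two identical silyloxy groups in 11 either departure gives 12.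

**9 to 7 to 6.** The two silicon–oxygen bonds are cut in turn. Silyl ester 7 is enolized to 8 and silylated on oxygen.

**5 to 4.** The benzyl–oxygen bond at pyrone C4 is cut. A free hydroxyl would destroy 9 by proton or silyl transfer, and benzyl matches the final hydrogenolysis. The forward step must alkylate the 4-oxygen of an ambident pyronate, not the lactone oxygen or C3.

**4 to 3 to 1 and 2.** The lactone bond O1–C2 is opened to triketo diester 3, and the bond from the acyl carbon to the oxoglutarate is then cut. Diester 1 supplies pyrone C2–C5 and the ester. Acid chloride 2 supplies C6, the pentyl chain and the ring oxygen. Only one six-membered lactone can form from 3, so the pyrone substitution pattern is fixed by connectivity.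

**19 to 18 to 17 to 16 to 14.** Ring A is traced back through the acid oxidation level, the benzyl ether, the methyl ether and the formyl carbon–carbon bond to resorcinol 14. A formyl group is preferred to direct carboxylation because its hydrogen bond to the C2 hydroxyl differentiates the two phenols of 16 for selective methylation at O4. The iminium salt 15 is the primary formylation product.

## Alternatives that were turned down

**Alternative 1:** Ring A is cut at C1–C2 and C5–C6, so that C1 and C6 are the alkyne carbons of an ynoate already on ring B and C2–C5 come from a dioxygenated diene.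
- Forward: benzyl 2,4-dihydroxy-6-pentylbenzoate A1 is acylated at its C4 hydroxyl to give benzyl 4-(hex-2-ynoyloxy)-2-hydroxy-6-pentylbenzoate A2. Heating A2 with 1,3-dimethoxy-1-(trimethylsilyloxy)buta-1,3-diene A3 should give benzyl stenosporate A4 after cycloaddition, loss of the alkoxy group at the ketal carbon and desilylation. A4 is one hydrogenolysis from the target.
- For: it is very short, the hindered ester is formed from a slim alkynoic acid, and ring A arrives with hydroxyl and methoxyl already differentiated.
- Against: a beta-alkyl ynoate is a sluggish dienophile. The aryl ynoate is also an activated ester and a Michael acceptor, so the nucleophilic diene can be C-acylated or add without closing the ring. The aromatization has the same leaving-group ambiguity, and the wrong choice gives a dimethyl ether. All the risk is taken on a substrate that already contains ring B.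
- Comparison: alternative 1 is stronger on step count and convergence. The chosen route runs its cycloaddition on the small pyrone 5 before any depside bond exists, uses acetal 9 in which the elimination cannot go wrong, and builds ring B from bulk acyclic materials.

**Alternative 2:** Ring B is cut at C1–C6 and C2–C3 at the oxidation level of a cyclohexanedione.
- Forward: dibenzyl malonate A5 adds in a Michael reaction to (E)-non-3-en-2-one A6, and the methyl ketone enolate closes by Dieckmann condensation onto a malonate ester. This gives benzyl 2-hydroxy-4-oxo-6-pentylcyclohex-2-ene-1-carboxylate A7 (racemic, trans), which is dehydrogenated to A1.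
- For: this is the most dependable way to such a ring. It is cheap, forms two bonds in one pot and has predictable regiochemistry. On reliability it is stronger than the chosen key step.
- Against: it makes two stereocentres only to destroy them. It needs a separate oxidation, and halogen-based dehydrogenation of an electron-rich ring risks nuclear halogenation and loss of the benzyl ester. A7 is a beta-keto ester that decarboxylates easily. In A1 the two phenols are distinguished only by a hydrogen bond.
- Comparison: the chosen route reaches the arene directly without an oxidant and with O2 and O4 in different protecting groups. Alternative 2 wins on precedent.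

**Alternative 3:** The depside carbonyl is cut on both sides, at the ring A aryl–carbonyl bond and at the carbonyl–oxygen bond.
- Forward: 2-iodo-1,5-dimethoxy-3-propylbenzene A8, carbon monoxide A9 and the C4 hydroxyl of A1 are joined by palladium-catalysed aryloxycarbonylation with a wide-bite-angle diphosphine and an amine base. The product is benzyl 4-[(2,4-dimethoxy-6-propylbenzoyl)oxy]-2-hydroxy-6-pentylbenzoate A10.
- For: no ring A acid has to be made, oxidized or activated, and it is the most convergent plan.
- Against: oxidative addition and insertion at an electron-rich aryl iodide with two ortho substituents should be slow. The acylpalladium must be captured by a weakly nucleophilic phenol to give an activated ester that the phenoxide can attack again. Afterwards the ring A C2 methyl ether must be cleaved with a boron trihalide in the presence of the C4 methyl ether, the depside ester and the benzyl ester. That is a Lewis acid step on the most sensitive compound of the route.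
- Comparison: alternative 3 is shorter. The chosen route finishes all oxygen differentiation before the coupling and ends with neutral hydrogenolysis.

Key step: step 6

## Route

Remark: diester 1 and divarinol 14 are taken to be purchasable; 3 is drawn as the triketone although it should exist as chelated enols.

**Step 1**
Reactants: 1 dibenzyl 3-oxopentanedioate; 2 hexanoyl chloride
Product: 3 dibenzyl 2-hexanoyl-3-oxopentanedioate
Conditions: MgCl2, pyridine, CH2Cl2, 0 °C to rt; 1 M HCl work-up
Reagents that add atoms: none
Why: Soft enolization of the beta-keto diester as its magnesium chelate and C-acylation by the acid chloride; chelation favours carbon over oxygen attack, and one equivalent of 2 limits double acylation.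

**Step 2**
Reactants: 3 dibenzyl 2-hexanoyl-3-oxopentanedioate
Product: 4 benzyl 4-hydroxy-2-oxo-6-pentyl-2H-pyran-5-carboxylate
Conditions: DBU (1.2 equiv), toluene, 80 °C; 1 M HCl work-up
Reagents that add atoms: none
Why: Base-mediated enol lactonization in which the enolate oxygen of the hexanoyl group attacks the remote benzyl ester and expels benzyl alcohol; this is the only six-membered closure open to 3, and the product is an aromatic, hydrogen-bonded 4-hydroxy-2-pyrone.

**Step 3**
Reactants: 4 benzyl 4-hydroxy-2-oxo-6-pentyl-2H-pyran-5-carboxylate
Product: 5 benzyl 4-(benzyloxy)-2-oxo-6-pentyl-2H-pyran-5-carboxylate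
Conditions: BnOH, PPh3, DIAD, THF, 0 °C to rt
Reagents that add atoms: benzyl alcohol, OCc1ccccc1
Why: Mitsunobu alkylation of the acidic 4-hydroxy-2-pyrone, a reaction type that delivers 4-alkoxy-2-pyrones in preference to 2-alkoxy-4-pyrones or C3-alkylated products; the neutral conditions leave the lactone and ester untouched.

**Step 4**
Reactants: 6 acetic acid
Product: 7 tert-butyldimethylsilyl acetate
Conditions: TBSCl, imidazole, CH2Cl2, 0 °C to rt
Reagents that add atoms: tert-butyldimethylsilyl chloride, CC(C)(C)[Si](C)(C)Cl
Why: Standard silylation of a carboxylic acid; the tert-butyldimethylsilyl ester is stable enough to be filtered and distilled.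

**Step 5**
Reactants: 7 tert-butyldimethylsilyl acetate
Product: 9 1,1-bis[(tert-butyldimethylsilyl)oxy]ethene, via lithium enolate 8 (not isolated)
Conditions: LiN(iPr)2, THF, −78 °C; then TBSCl, DMPU, −78 °C to rt; non-aqueous work-up
Reagents that add atoms: tert-butyldimethylsilyl chloride, CC(C)(C)[Si](C)(C)Cl
Why: Kinetic deprotonation of the silyl ester and O-silylation of the enolate, the usual preparation of ketene bis-silyl acetals; the polar cosolvent favours silylation at oxygen over carbon.

**Step 6**
Reactants: 5 benzyl 4-(benzyloxy)-2-oxo-6-pentyl-2H-pyran-5-carboxylate; 9 1,1-bis[(tert-butyldimethylsilyl)oxy]ethene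
Product: 12 benzyl 2-(benzyloxy)-4-[(tert-butyldimethylsilyl)oxy]-6-pentylbenzoate, via bridged bicyclic lactone 10 (not isolated), via cyclohexadiene bis-silyl ketal 11 (not isolated)
Conditions: 9 (4 equiv), toluene, 140 °C, sealed tube
Reagents that add atoms: none
Why: This is the inverse-electron-demand Diels–Alder reaction of a 2-pyrone-5-carboxylate with a ketene acetal, the closest known case being the conversion of coumalate esters and ketene dialkyl acetals into 4-alkoxybenzoates. The electron-rich CH2 terminus of 9 should bond to pyrone C6, which is the beta carbon of the unsaturated ester and the delta carbon of the dienyl lactone, while the ketal carbon bonds to C3, the alpha carbon of the lactone; this forms ring B C5–C6 and C3–C4 and gives the bridged lactone 10. The six-membered carbocycle is closed by a [4+2] cycloaddition in which both bonds form on the same face of the pyrone through a boat-like six-membered transition state, probably asynchronously with the bond to C6 leading. Cycloreversion of 10 expels the lactone bridge as carbon dioxide and leaves diene 11, and 1,2-elimination of tert-butyldimethylsilanol across C4–C5 then gives the arene. The two bridgehead stereocentres of 10 are transient and are erased on aromatization, so no stereocontrol is needed. The selectivity required is regiochemical, oxygen at C4 and not at C5, and the matched polarity of the two partners secures it. The chemoselectivity of the aromatization is secured by the two identical silyloxy groups on the ketal carbon, since whichever leaves the product is the same silyl ether. Because the 4-benzyloxy donor and the 6-pentyl group make 5 less reactive than a coumalate, heat and an excess of 9 are planned.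

**Step 7**
Reactants: 12 benzyl 2-(benzyloxy)-4-[(tert-butyldimethylsilyl)oxy]-6-pentylbenzoate
Product: 13 benzyl 2-(benzyloxy)-4-hydroxy-6-pentylbenzoate
Conditions: Bu4NF, AcOH, THF, 0 °C
Reagents that add atoms: none
Why: Fluoride cleavage of an aryl silyl ether; acetic acid buffers the phenoxide so that the benzyl ester is not attacked, and the benzyl ether is inert.

**Step 8**
Reactants: 14 divarinol (5-propylbenzene-1,3-diol)
Product: 16 2,4-dihydroxy-6-propylbenzaldehyde, via aryl iminium chloride 15 (not isolated)
Conditions: POCl3, DMF, 0 °C to rt; then H2O, 50 °C
Reagents that add atoms: N,N-dimethylformamide, CN(C)C=O; water, O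
Why: Vilsmeier–Haack formylation of a 5-alkylresorcinol, which should occur mainly at the position ortho to one hydroxyl and para to the other (next to the propyl group) and not between the two hydroxyls; hydrolysis of the iminium salt releases the aldehyde.

**Step 9**
Reactants: 16 2,4-dihydroxy-6-propylbenzaldehyde
Product: 17 2-hydroxy-4-methoxy-6-propylbenzaldehyde
Conditions: MeI (1.05 equiv), K2CO3 (1.0 equiv), acetone, rt
Reagents that add atoms: iodomethane, CI
Why: Williamson etherification; the C2 hydroxyl is held in a hydrogen bond to the formyl group, so the more acidic and freer C4 hydroxyl para to the aldehyde should be methylated selectively.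

**Step 10**
Reactants: 17 2-hydroxy-4-methoxy-6-propylbenzaldehyde
Product: 18 2-(benzyloxy)-4-methoxy-6-propylbenzaldehyde
Conditions: BnBr, K2CO3, DMF, 60 °C
Reagents that add atoms: benzyl bromide, BrCc1ccccc1
Why: Williamson benzylation of the remaining chelated phenol, which needs a polar solvent and warming but has no competing site.

**Step 11**
Reactants: 18 2-(benzyloxy)-4-methoxy-6-propylbenzaldehyde
Product: 19 2-(benzyloxy)-4-methoxy-6-propylbenzoic acid
Conditions: NaClO2, NaH2PO4, 2-methyl-2-butene, t-BuOH/H2O, rt
Reagents that add atoms: sodium chlorite, [Na+].[O-]Cl=O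
Why: Pinnick oxidation, which tolerates hindered aryl aldehydes; the alkene scavenges hypochlorous acid and so protects the electron-rich ring from chlorination.

**Step 12**
Reactants: 19 2-(benzyloxy)-4-methoxy-6-propylbenzoic acid; 13 benzyl 2-(benzyloxy)-4-hydroxy-6-pentylbenzoate
Product: 21 benzyl 2-(benzyloxy)-4-{[2-(benzyloxy)-4-methoxy-6-propylbenzoyl]oxy}-6-pentylbenzoate, via mixed trifluoroacetic anhydride 20 (not isolated)
Conditions: (CF3CO)2O, toluene, rt
Reagents that add atoms: none
Why: Esterification through a mixed trifluoroacetic anhydride, the standard activation for depside formation; the electron-rich 2,6-disubstituted acyl group reacts with acylium character, which overcomes the steric hindrance, and 13 offers only one hydroxyl.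

**Step 13**
Reactants: 21 benzyl 2-(benzyloxy)-4-{[2-(benzyloxy)-4-methoxy-6-propylbenzoyl]oxy}-6-pentylbenzoate
Product: 22 stenosporic acid
Conditions: H2 (1 atm), 10% Pd/C, EtOAc, rt
Reagents that add atoms: none
Why: Catalytic hydrogenolysis removes the two benzyl ethers and the benzyl ester in one neutral operation; the aryl ester, the methyl ether and the arenes are not reduced, and the absence of acid, base and heat avoids decarboxylation.

## Compound list

1 | dibenzyl 3-oxopentanedioate | O=C(CC(=O)OCc1ccccc1)CC(=O)OCc1ccccc1 | starting material
2 | hexanoyl chloride | CCCCCC(=O)Cl | starting material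
3 | dibenzyl 2-hexanoyl-3-oxopentanedioate (keto form drawn, C2 configurationally labile) | CCCCCC(=O)C(C(=O)OCc1ccccc1)C(=O)CC(=O)OCc1ccccc1 | intermediate
4 | benzyl 4-hydroxy-2-oxo-6-pentyl-2H-pyran-5-carboxylate | CCCCCc1oc(=O)cc(O)c1C(=O)OCc1ccccc1 | intermediate
5 | benzyl 4-(benzyloxy)-2-oxo-6-pentyl-2H-pyran-5-carboxylate | CCCCCc1oc(=O)cc(OCc2ccccc2)c1C(=O)OCc1ccccc1 | intermediate
6 | acetic acid | CC(=O)O | starting material
7 | tert-butyldimethylsilyl acetate | CC(=O)O[Si](C)(C)C(C)(C)C | intermediate
8 | lithium 1-[(tert-butyldimethylsilyl)oxy]ethenolate | [Li+].C=C([O-])O[Si](C)(C)C(C)(C)C | intermediate (not isolated)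
9 | 1,1-bis[(tert-butyldimethylsilyl)oxy]ethene | C=C(O[Si](C)(C)C(C)(C)C)O[Si](C)(C)C(C)(C)C | intermediate
10 | benzyl 5-(benzyloxy)-8,8-bis[(tert-butyldimethylsilyl)oxy]-3-oxo-1-pentyl-2-oxabicyclo[2.2.2]oct-5-ene-6-carboxylate (racemic, one enantiomer drawn) | CCCCC[C@]12CC(O[Si](C)(C)C(C)(C)C)(O[Si](C)(C)C(C)(C)C)[C@H](C(=O)O1)C(OCc1ccccc1)=C2C(=O)OCc1ccccc1 | intermediate (not isolated)
11 | benzyl 6-(benzyloxy)-4,4-bis[(tert-butyldimethylsilyl)oxy]-2-pentylcyclohexa-1,5-diene-1-carboxylate | CCCCCC1=C(C(=O)OCc2ccccc2)C(OCc2ccccc2)=CC(O[Si](C)(C)C(C)(C)C)(O[Si](C)(C)C(C)(C)C)C1 | intermediate (not isolated)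
12 | benzyl 2-(benzyloxy)-4-[(tert-butyldimethylsilyl)oxy]-6-pentylbenzoate | CCCCCc1cc(O[Si](C)(C)C(C)(C)C)cc(OCc2ccccc2)c1C(=O)OCc1ccccc1 | intermediate
13 | benzyl 2-(benzyloxy)-4-hydroxy-6-pentylbenzoate | CCCCCc1cc(O)cc(OCc2ccccc2)c1C(=O)OCc1ccccc1 | intermediate
14 | divarinol (5-propylbenzene-1,3-diol) | CCCc1cc(O)cc(O)c1 | starting material
15 | N-[(2,4-dihydroxy-6-propylphenyl)methylidene]-N-methylmethanaminium chloride | CCCc1cc(O)cc(O)c1C=[N+](C)C.[Cl-] | intermediate (not isolated)
16 | 2,4-dihydroxy-6-propylbenzaldehyde | CCCc1cc(O)cc(O)c1C=O | intermediate
17 | 2-hydroxy-4-methoxy-6-propylbenzaldehyde | CCCc1cc(OC)cc(O)c1C=O | intermediate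
18 | 2-(benzyloxy)-4-methoxy-6-propylbenzaldehyde | CCCc1cc(OC)cc(OCc2ccccc2)c1C=O | intermediate
19 | 2-(benzyloxy)-4-methoxy-6-propylbenzoic acid | CCCc1cc(OC)cc(OCc2ccccc2)c1C(=O)O | intermediate
20 | 2-(benzyloxy)-4-methoxy-6-propylbenzoic trifluoroacetic anhydride | CCCc1cc(OC)cc(OCc2ccccc2)c1C(=O)OC(=O)C(F)(F)F | intermediate (not isolated)
21 | benzyl 2-(benzyloxy)-4-{[2-(benzyloxy)-4-methoxy-6-propylbenzoyl]oxy}-6-pentylbenzoate | CCCCCc1cc(OC(=O)c2c(OCc3ccccc3)cc(OC)cc2CCC)cc(OCc2ccccc2)c1C(=O)OCc1ccccc1 | intermediate
22 | stenosporic acid, 2-hydroxy-4-[(2-hydroxy-4-methoxy-6-propylbenzoyl)oxy]-6-pentylbenzoic acid | CCCCCc1cc(OC(=O)c2c(O)cc(OC)cc2CCC)cc(O)c1C(=O)O | target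

## Step count and least certain steps

Total step count: 13. Longest linear sequence: 7 steps (steps 1, 2, 3, 6, 7, 12, 13, from 1 to 22). The ring A branch (steps 8–11) and the ketene acetal branch (steps 4–5) are convergent.

**Step 6 (key step).** The most likely failure is that the cycloaddition does not start. The C4 donor, the ester twisted between two neighbours and the alkyl group at the carbon to be attacked all lower the reactivity of 5, so thermal O-to-C silyl migration or decomposition of 9 may win at the temperature required. A second failure is a stepwise addition at C6 followed by silyl transfer to the pyrone enolate oxygen in place of ring closure at C3, which would divert material to open-chain adducts. The fallback gives up the construction of ring B and uses known depside chemistry. It sets out from acid 19 and comes back at 22. Commercial olivetolic acid F1 is alkylated on the carboxylate alone (BnBr, KHCO3, DMF) to give benzyl 2,4-dihydroxy-6-pentylbenzoate F2. F2 is acylated by 19 under the conditions of step 12 at its C4 hydroxyl, the C2 hydroxyl being deactivated by its hydrogen bond to the ester. This gives benzyl 4-{[2-(benzyloxy)-4-methoxy-6-propylbenzoyl]oxy}-2-hydroxy-6-pentylbenzoate F3, and hydrogenolysis as in step 13 gives 22.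

**Step 3.** The pyronate is ambident, so alkylation may take place at the lactone carbonyl oxygen or at C3 in place of the 4-oxygen, and the hydrogen-bonded hydroxyl may react slowly. The fallback replaces alkylation of the pyrone by substitution on it. It sets out from 4 and comes back at 5. Treatment of 4 with POCl3 and Et3N should give benzyl 4-chloro-2-oxo-6-pentyl-2H-pyran-5-carboxylate F4, a vinylogous acid chloride. Benzyl alcohol with K2CO3 in MeCN should displace the chloride by addition–elimination at C4, the only carbon that carries a leaving group, to give 5.

**Step 1 (with step 2).** O-acylation or double acylation of 1 may compete, and the tricarbonyl compound 3 may lose an acyl group by retro-Claisen cleavage during cyclization. The fallback assembles the pyrone from the other side. It sets out from 2 and comes back at 4. Acylation of Meldrum's acid with 2 (pyridine, CH2Cl2) gives 5-(1-hydroxyhexylidene)-2,2-dimethyl-1,3-dioxane-4,6-dione F5. Heating F5 with benzyl alcohol in toluene gives benzyl 3-oxooctanoate F6. Condensation of F6 with malonyl dichloride, by C-acylation and then enol O-acylation, is a known route to 4-hydroxy-2-pyrone-5-carboxylates and should give 4.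

**Step 12.** Acyl transfer from the hindered acid may be slow, so trifluoroacetylation of the phenol or acid-induced loss of a benzyl ether from the acylium intermediate may compete. The fallback changes the acyl donor to a ketene. It sets out from 19 and comes back at 22. Hydrogenolysis of 19 gives 2-hydroxy-4-methoxy-6-propylbenzoic acid F7. Acetone with trifluoroacetic anhydride and trifluoroacetic acid converts F7 into 7-methoxy-2,2-dimethyl-5-propyl-4H-1,3-benzodioxin-4-one F8. Irradiation of F8 at about 300 nm with 13 releases acetone and an ortho-quinone ketene, which the phenol traps to give benzyl 2-(benzyloxy)-4-[(2-hydroxy-4-methoxy-6-propylbenzoyl)oxy]-6-pentylbenzoate F9. Hydrogenolysis as in step 13 gives 22.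

## Further compounds

F1 | step 6 | olivetolic acid (2,4-dihydroxy-6-pentylbenzoic acid) | CCCCCc1cc(O)cc(O)c1C(=O)O
F2 | step 6 | benzyl 2,4-dihydroxy-6-pentylbenzoate | CCCCCc1cc(O)cc(O)c1C(=O)OCc1ccccc1
F3 | step 6 | benzyl 4-{[2-(benzyloxy)-4-methoxy-6-propylbenzoyl]oxy}-2-hydroxy-6-pentylbenzoate | CCCCCc1cc(OC(=O)c2c(OCc3ccccc3)cc(OC)cc2CCC)cc(O)c1C(=O)OCc1ccccc1
F4 | step 3 | benzyl 4-chloro-2-oxo-6-pentyl-2H-pyran-5-carboxylate | CCCCCc1oc(=O)cc(Cl)c1C(=O)OCc1ccccc1
F5 | step 1 | 5-(1-hydroxyhexylidene)-2,2-dimethyl-1,3-dioxane-4,6-dione | CCCCCC(O)=C1C(=O)OC(C)(C)OC1=O
F6 | step 1 | benzyl 3-oxooctanoate | CCCCCC(=O)CC(=O)OCc1ccccc1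
F7 | step 12 | 2-hydroxy-4-methoxy-6-propylbenzoic acid | CCCc1cc(OC)cc(O)c1C(=O)O
F8 | step 12 | 7-methoxy-2,2-dimethyl-5-propyl-4H-1,3-benzodioxin-4-one | CCCc1cc(OC)cc2OC(C)(C)OC(=O)c12
F9 | step 12 | benzyl 2-(benzyloxy)-4-[(2-hydroxy-4-methoxy-6-propylbenzoyl)oxy]-6-pentylbenzoate | CCCCCc1cc(OC(=O)c2c(O)cc(OC)cc2CCC)cc(OCc2ccccc2)c1C(=O)OCc1ccccc1
A1 | alternative 1 | benzyl 2,4-dihydroxy-6-pentylbenzoate | CCCCCc1cc(O)cc(O)c1C(=O)OCc1ccccc1
A2 | alternative 1 | benzyl 4-(hex-2-ynoyloxy)-2-hydroxy-6-pentylbenzoate | CCCCCc1cc(OC(=O)C#CCCC)cc(O)c1C(=O)OCc1ccccc1
A3 | alternative 1 | 1,3-dimethoxy-1-(trimethylsilyloxy)buta-1,3-diene | C=C(OC)C=C(OC)O[Si](C)(C)C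
A4 | alternative 1 | benzyl stenosporate, benzyl 2-hydroxy-4-[(2-hydroxy-4-methoxy-6-propylbenzoyl)oxy]-6-pentylbenzoate | CCCCCc1cc(OC(=O)c2c(O)cc(OC)cc2CCC)cc(O)c1C(=O)OCc1ccccc1
A5 | alternative 2 | dibenzyl malonate | O=C(CC(=O)OCc1ccccc1)OCc1ccccc1
A6 | alternative 2 | (E)-non-3-en-2-one | CCCCC/C=C/C(C)=O
A7 | alternative 2 | benzyl 2-hydroxy-4-oxo-6-pentylcyclohex-2-ene-1-carboxylate (racemic trans, one enantiomer drawn) | CCCCC[C@@H]1CC(=O)C=C(O)[C@H]1C(=O)OCc1ccccc1
A8 | alternative 3 | 2-iodo-1,5-dimethoxy-3-propylbenzene | CCCc1cc(OC)cc(OC)c1I
A9 | alternative 3 | carbon monoxide | [C-]#[O+]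
A10 | alternative 3 | benzyl 4-[(2,4-dimethoxy-6-propylbenzoyl)oxy]-2-hydroxy-6-pentylbenzoate | CCCCCc1cc(OC(=O)c2c(OC)cc(OC)cc2CCC)cc(O)c1C(=O)OCc1ccccc1
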